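Positions are given in chromene numbering (O1, C2, C3, C4, C4a, C5 to C8, C8a), also for the quinone intermediates. The target has no stereocentre, so nothing has to be set; the only stereochemical element is the geometry of one transient exocyclic alkene, which equilibrates.
Enabling feature: the oxygens on C6 and C8a stand para on the benzenoid ring, so this ring is a masked 1,4-benzoquinone. At that oxidation level C8, the most electron-rich carbon of the arene, becomes the β-carbon of the C6 enone and can be joined to C3 of indole, a carbon of the same natural polarity.
A methoxy group on C7 would make C8 the electron-rich α-carbon of a vinylogous ester. Bromine therefore stands in for it, and a second bromine for the prenyl carbon on C4a, until both aryl–indole bonds are made.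
Retrosynthetic cuts: O1–C2 (retro oxa-6π and tautomerisation to a prenylquinone), C4a–CH2 (Stille), C7–OMe (addition–elimination), then C8–C3 of indole (key step) and last C5–C3 of indole.
Forward order: the purchased quinone ring takes up indole at C5 and then at C8. One of the two now equivalent bromides is exchanged for methoxide and the other for prenyl. The pyran ring is closed last, in an event that also rebuilds the benzenoid ring and frees the C6 hydroxyl, so no protecting group is needed.

Key step: step 2

Step 1
Reactants: 1 2,5-dibromo-1,4-benzoquinone; 2 1H-indole
Product: 4 2,5-dibromo-3-(1H-indol-3-yl)-1,4-benzoquinone, via hydroquinone adduct 3 (not isolated)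
Conditions: indole (1.0 equiv), conc. HCl (cat.), THF, rt; then DDQ (1.0 equiv), rt
Reagents that add atoms: none
Why: Acid-catalysed conjugate (Michael-type Friedel–Crafts) addition of indole C3 to a ring C–H carbon of a 2,5-dihaloquinone with DDQ re-oxidation is an established entry to 3-(indol-3-yl)quinones, and it should stop after one addition because the new indolyl group deactivates the quinone by push–pull conjugation.

Step 2
Reactants: 4 2,5-dibromo-3-(1H-indol-3-yl)-1,4-benzoquinone; 2 1H-indole
Product: 6 2,5-dibromo-3,6-di(1H-indol-3-yl)-1,4-benzoquinone, via hydroquinone adduct 5 (not isolated)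
Conditions: indole (1.5 equiv), conc. H2SO4 (cat.), AcOH, 50 °C; then DDQ (1.0 equiv), THF, rt
Reagents that add atoms: none
Why: Protonation of the C6 carbonyl, the one that is not in vinylogous-amide conjugation with the indole already on C5, makes the only ring C–H carbon, C8, the β-terminus of an activated bromo-enone; indole C3 attacks there, loss of the C3 proton and enolisation give hydroquinone 5, and DDQ restores the quinone level, so two carbons that are both nucleophilic in the target are joined in a net dehydrogenative C–H/C–H coupling. The closest known reaction type is the acid-catalysed conjugate addition of indoles to 2,5-dihalo-1,4-benzoquinones with DDQ re-oxidation, as used for bis(indolyl)quinones. No ring is closed and no stereocentre is formed. The step needs site selectivity between C8–H and the two C–Br carbons: attack at C8 alone keeps the push–pull chain indole–C5=C4a–C8a=O intact, places the developing enol next to the inductively stabilising bromine on C7 and ends in irreversible aromatisation, whereas attack at C7 or C4a breaks that conjugation. Indole should react through C3 and not through N1 or C2, because C3 is its most nucleophilic site under acid. Product 6 is centrosymmetric, so the two bromine helpers that remain are equivalent and the next step needs no regiocontrol.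

Step 3
Reactants: 6 2,5-dibromo-3,6-di(1H-indol-3-yl)-1,4-benzoquinone
Product: 7 2-bromo-3,6-di(1H-indol-3-yl)-5-methoxy-1,4-benzoquinone
Conditions: NaOMe (1.05 equiv), MeOH–THF, 0 °C to rt
Reagents that add atoms: sodium methoxide, [Na+].[O-]C
Why: Vinylogous acyl substitution (addition–elimination) of a quinone C–Br by an oxygen nucleophile is the standard exchange in the bis(indolyl)dihaloquinone series, either bromide of 6 gives the same product, and with methoxide as the limiting reagent the reaction should stop at 7 because the donor methoxy group lowers the electrophilicity of the ring.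

Step 4
Reactants: 7 2-bromo-3,6-di(1H-indol-3-yl)-5-methoxy-1,4-benzoquinone; 8 tributyl(3-methylbut-2-en-1-yl)stannane
Product: 9 2,5-di(1H-indol-3-yl)-3-methoxy-6-(3-methylbut-2-en-1-yl)-1,4-benzoquinone
Conditions: Pd2(dba)3 (5 mol %), AsPh3 (20 mol %), 1,4-dioxane, 70 °C, Ar
Reagents that add atoms: none
Why: In this Stille coupling the C4a–Br bond is a vinylogous acyl bromide that adds to zerovalent palladium, bromo(methoxy)quinones being established cross-coupling partners; the η3-prenyl palladium intermediate should form the C–C bond at its unsubstituted terminus next to the crowded quinonyl group, and the neutral medium spares the base-sensitive product.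

Step 5
Reactants: 9 2,5-di(1H-indol-3-yl)-3-methoxy-6-(3-methylbut-2-en-1-yl)-1,4-benzoquinone
Product: 11 kumbicin C, via ortho-quinone methide 10 (not isolated)
Conditions: pyridine, 115 °C, Ar
Reagents that add atoms: none
Why: The base removes a proton from the prenyl CH2, which is allylic and vinylogously α to the C6 carbonyl; reprotonation on the C6 oxygen gives ortho-quinone methide 10, whose oxa-6π electrocyclisation (C8a oxygen onto the CMe2 terminus) closes the pyran ring and restores the benzenoid ring, as known for the prenylquinone-to-chromenol isomerisation, with the regiochemistry fixed because only the C8a carbonyl adjoins C4a and with the alkene isomers of 10 equilibrating through 9.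

Compound list
1 | 2,5-dibromo-1,4-benzoquinone | O=C1C=C(Br)C(=O)C=C1Br | starting material
2 | 1H-indole | c1ccc2[nH]ccc2c1 | starting material
3 | 2,5-dibromo-3-(1H-indol-3-yl)benzene-1,4-diol | Oc1cc(Br)c(O)c(-c2c[nH]c3ccccc23)c1Br | intermediate
4 | 2,5-dibromo-3-(1H-indol-3-yl)-1,4-benzoquinone | O=C1C=C(Br)C(=O)C(c2c[nH]c3ccccc23)=C1Br | intermediate
5 | 2,5-dibromo-3,6-di(1H-indol-3-yl)benzene-1,4-diol | Oc1c(Br)c(-c2c[nH]c3ccccc23)c(O)c(Br)c1-c1c[nH]c2ccccc12 | intermediate
6 | 2,5-dibromo-3,6-di(1H-indol-3-yl)-1,4-benzoquinone | O=C1C(Br)=C(c2c[nH]c3ccccc23)C(=O)C(Br)=C1c1c[nH]c2ccccc12 | intermediate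
7 | 2-bromo-3,6-di(1H-indol-3-yl)-5-methoxy-1,4-benzoquinone | COC1=C(c2c[nH]c3ccccc23)C(=O)C(Br)=C(c2c[nH]c3ccccc23)C1=O | intermediate
8 | tributyl(3-methylbut-2-en-1-yl)stannane | CCCC[Sn](CCCC)(CCCC)CC=C(C)C | starting material
9 | 2,5-di(1H-indol-3-yl)-3-methoxy-6-(3-methylbut-2-en-1-yl)-1,4-benzoquinone | COC1=C(c2c[nH]c3ccccc23)C(=O)C(CC=C(C)C)=C(c2c[nH]c3ccccc23)C1=O | intermediate
10 | (6Z)-4-hydroxy-2,5-di(1H-indol-3-yl)-3-methoxy-6-(3-methylbut-2-en-1-ylidene)cyclohexa-2,4-dien-1-one | COC1=C(c2c[nH]c3ccccc23)C(=O)/C(=C\C=C(C)C)C(c2c[nH]c3ccccc23)=C1O | intermediate
11 | kumbicin C, 5,8-di(1H-indol-3-yl)-7-methoxy-2,2-dimethyl-2H-chromen-6-ol | COc1c(O)c(-c2c[nH]c3ccccc23)c2c(c1-c1c[nH]c3ccccc13)OC(C)(C)C=C2 | target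

Total step count: 5. Longest linear sequence: 5 steps (1, 4, 6, 7, 9, 11).

Steps most likely to fail

Step 4. Oxidative addition at the hindered, electron-rich C4a–Br bond may be slow. The quinone may be reduced by the palladium–stannane couple. The allyl unit may also be transferred through its tertiary terminus (reverse prenylation). The fallback sets out from 7 and inverts the polarity at C4a from cross-coupling electrophile to arene nucleophile. Hydrogenolysis (H2, Pd/C, NaOAc, MeOH–EtOAc) should reduce the quinone and cleave the C–Br bond to give 2,5-di(1H-indol-3-yl)-3-methoxybenzene-1,4-diol F1, which is handled under argon. In F1, C4a–H is the only free ring position; it lies ortho to the C8a hydroxyl and para to the C7 methoxy group. Ortho-selective chromenylation with 3-methylbut-2-enal (PhB(OH)2, AcOH, toluene, reflux with removal of water) should pass through a benzodioxaborin that fragments to the same ortho-quinone methide. The route is thus rejoined at 10 and hence at 11.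

Step 3. The second displacement may compete with the first. Alternatively the exchange may stall because methoxide is tied up in deprotonating the acidic indole N–H groups. The fallback sets out from 6 and replaces stoichiometric control by charge control. Aqueous KOH in THF at rt should displace one bromide, and the product then exists as a hydroxyquinone anion (a vinylogous carboxylate) whose charge shuts down the second displacement. Acidification should give 2-bromo-5-hydroxy-3,6-di(1H-indol-3-yl)-1,4-benzoquinone F2. Vinylogous Fischer esterification of F2 (MeOH, HCl cat., reflux) touches only the acidic quinone hydroxyl and not the N–H groups, and returns to the route at 7.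

Step 2. Acid-induced oligomerisation of indole may outrun its slow addition to the push–pull deactivated quinone 4. The fallback sets out from 2 and replaces the acid-catalysed C–H addition and re-oxidation by a base-mediated ipso substitution that needs neither acid nor oxidant. Indole and tetrabromo-1,4-benzoquinone (Cs2CO3, MeCN, rt) should give 2,3,5-tribromo-6-(1H-indol-3-yl)-1,4-benzoquinone F3 by addition–elimination through C3. A second equivalent of indole under the same conditions should displace the bromide para to the first indolyl group, the only position whose attack keeps the push–pull conjugation. This returns to the route at 6.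

Further compounds
F1 | step 4 | 2,5-di(1H-indol-3-yl)-3-methoxybenzene-1,4-diol | COc1c(O)c(-c2c[nH]c3ccccc23)cc(O)c1-c1c[nH]c2ccccc12
F2 | step 3 | 2-bromo-5-hydroxy-3,6-di(1H-indol-3-yl)-1,4-benzoquinone | OC1=C(c2c[nH]c3ccccc23)C(=O)C(Br)=C(c2c[nH]c3ccccc23)C1=O
F3 | step 2 | 2,3,5-tribromo-6-(1H-indol-3-yl)-1,4-benzoquinone | O=C1C(Br)=C(Br)C(=O)C(c2c[nH]c3ccccc23)=C1Br
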